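**Remarks on the chemistry (assumptions)**
- Carbons carry briarane numbering throughout: C1 (quaternary, methyl C15), C2 (OAc), C3=C4, C5(=C16H2), C6 (Cl), C7 (lactone O), C8 (OH), C9 (OAc), C10, C11 (methyl C20), C12 (C=O), C13, C14 (butyrate), C17 (methyl C18), C19 (lactone C=O).
- Compound 13 is drawn as the triketone; it should exist as the enol of the ring 1,3-dione.
- Aldol adduct 18 (C4) and ring-closure product 26 (C6) are carried as epimer mixtures, because these centres are erased in the following step.
- Isopropenylmagnesium bromide and ethyl 2-[bis(2,2,2-trifluoroethoxy)phosphoryl]propanoate are taken as commercial reagents.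

**Retrosynthetic overview**
1. Target ⇐ oxidative lactonisation (C19 to O7) of a 7,8,19-triol; C6–Cl ⇐ invertive chlorination of a C6 allylic alcohol; ten-membered ring ⇐ intramolecular Nozaki–Hiyama–Kishi closure of C5–C6 (C5 vinyl bromide, C6 aldehyde).
2. C3–C5/C16 arm ⇐ aldol condensation of the C2 methyl ketone (C3) with 2-bromoacrolein; the C2 and C14 carbinols ⇐ reduction of the two ketones that the key step leaves at these positions.
3. Six-membered ring ⇐ one-pot Michael/Claisen [3+3] union of 3-methylpentane-2,4-dione with butenolide 10 (C1–C10 by conjugate addition, C12–C13 by ring-opening Claisen acylation). Enabling feature: C12=O and C14–O are 1,3-related across C13, C1 lies between the oxygenated carbons C14 and C2 (a 2-methyl-1,3-diketone unit), and O9 is γ to C12, so that C12–C11–C10–C9–O9 is an α-methylbutenolide.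
4. Butenolide 10 ⇐ diacetone-D-glucose (glucose C1–C4 become C6–C9; the C8 branch comes from Grignard addition and hydroboration).
5. Ring order: six-membered carbocycle (step 9), ten-membered carbocycle (step 19), γ-lactone (step 24).

Key step: step 9

**Route**

Step 1
Reactants: 1 1,2:5,6-di-O-isopropylidene-α-D-glucofuranose
Product: 2 1,2:5,6-di-O-isopropylidene-α-D-ribo-hexofuranos-3-ulose
Conditions: Dess–Martin periodinane, NaHCO3, CH2Cl2, rt
Reagents that add atoms: none
Why: Dess–Martin oxidation of the single free secondary hydroxyl to the 3-ketone, with both acetonides stable to the buffered oxidant; no stereocentre is created.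

Step 2
Reactants: 2 1,2:5,6-di-O-isopropylidene-α-D-ribo-hexofuranos-3-ulose
Product: 3 3-C-isopropenyl-1,2:5,6-di-O-isopropylidene-α-D-allofuranose
Conditions: isopropenylmagnesium bromide, THF, −78 °C; aq. NH4Cl
Reagents that add atoms: isopropenylmagnesium bromide, C=C(C)[Mg]Br
Why: Grignard 1,2-addition to the ketone from the β (exo) face, because the cis-fused 1,2-O-isopropylidene ring shields the α face, which should give the tertiary alcohol with the C8 configuration of the target (hydroxyl α, carbon branch β).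

Step 3
Reactants: 3 3-C-isopropenyl-1,2:5,6-di-O-isopropylidene-α-D-allofuranose
Product: 4 3-C-[(2S)-1-hydroxypropan-2-yl]-1,2:5,6-di-O-isopropylidene-α-D-allofuranose
Conditions: BH3·THF, THF, 0 °C to rt; then NaOH, H2O2, 0 °C
Reagents that add atoms: hydrogen peroxide, OO
Why: Hydroboration–oxidation (anti-Markovnikov) of the 1,1-disubstituted alkene, in which borane should attack the alkene face turned away from the C4 side chain while the C3–O bond eclipses the C=CH2 bond, so that hydrogen reaches C17 from the side of C2 and the C17 configuration of the target results.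

Step 4
Reactants: 4 3-C-[(2S)-1-hydroxypropan-2-yl]-1,2:5,6-di-O-isopropylidene-α-D-allofuranose
Product: 5 primary tert-butyldiphenylsilyl (TBDPS) ether of 4 (C19–OTBDPS, tertiary C8–OH free)
Conditions: TBDPSCl, imidazole, DMF, rt
Reagents that add atoms: tert-butyl(chloro)diphenylsilane, CC(C)(C)[Si](Cl)(c1ccccc1)c1ccccc1
Why: Silylation of the primary hydroxyl in preference to the hindered tertiary one (steric selectivity of the bulky silyl chloride); no stereocentre is touched.

Step 5
Reactants: 5 primary TBDPS ether of 4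
Product: 6 3-C-[(2S)-1-(TBDPS-oxy)propan-2-yl]-1,2-O-isopropylidene-α-D-ribo-pentodialdo-1,4-furanose (C10 aldehyde)
Conditions: H5IO6, EtOAc, rt
Reagents that add atoms: none
Why: One-pot selective hydrolysis of the terminal 5,6-acetonide and glycol cleavage by periodic acid, which leaves the more robust cis-fused 1,2-acetonide and unmasks C10 as an aldehyde without touching a stereocentre.

Step 6
Reactants: 6 C10 aldehyde
Product: 7 ethyl (Z)-2-methyl-enoate (C10=C11, C12 ester) on the furanose
Conditions: ethyl 2-[bis(2,2,2-trifluoroethoxy)phosphoryl]propanoate, KN(SiMe3)2, 18-crown-6, THF, −78 °C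
Reagents that add atoms: ethyl 2-[bis(2,2,2-trifluoroethoxy)phosphoryl]propanoate, CCOC(=O)C(C)P(=O)(OCC(F)(F)F)OCC(F)(F)F
Why: Still–Gennari variant of the Horner–Wadsworth–Emmons reaction, whose kinetic control should give the (Z)-2-methyl enoate needed for the later lactonisation; no new stereocentre.

Step 7
Reactants: 7 ethyl (Z)-2-methyl-enoate on the furanose
Product: 9 α-methylbutenolide 7,8-diol with C6 as 1,3-dithiane and C19–OTBDPS, via open-chain hydroxy ester dithiane 8 (not isolated)
Conditions: propane-1,3-dithiol, BF3·OEt2, CH2Cl2, −20 °C to 0 °C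
Reagents that add atoms: propane-1,3-dithiol, SCCCS
Why: BF3-promoted transthioacetalisation of the anomeric acetal opens the furanose to the C6 dithiane, and the liberated C9 hydroxyl (the former ring oxygen) closes onto the (Z)-ester in a 5-exo-trig lactonisation to the α-methylbutenolide; C7, C8, C9 and C17 are carried over unchanged.

Step 8
Reactants: 9 α-methylbutenolide 7,8-diol
Product: 10 butenolide 7,8-O-isopropylidene acetal (C6 dithiane, C19–OTBDPS)
Conditions: 2-methoxypropene, PPTS (cat.), CH2Cl2, 0 °C to rt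
Reagents that add atoms: 2-methoxypropene, COC(C)=C
Why: Acid-catalysed acetonide formation on the only 1,2-diol (secondary C7–OH, tertiary C8–OH), which protects both oxygens against translactonisation and oxa-Michael addition in the next step; no stereocentre is touched.

Step 9
Reactants: 10 butenolide 7,8-O-isopropylidene acetal; 11 3-methylpentane-2,4-dione
Product: 13 2-acetyl-2-methylcyclohexane-1,3-dione carrying the C11 methyl and the C10 side chain with free C9–OH, via Michael adduct lactone 12 (not isolated)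
Conditions: 11 (3 equiv), DBU (0.3 equiv), THF, 40 °C; then KOt-Bu (4 equiv), 18-crown-6, THF, 0 °C to rt; AcOH
Reagents that add atoms: none
Why: Base-mediated Michael–Claisen [3+3] annulation: the enolate of 11 adds through C1 to C10 of the butenolide (bond C1–C10), the lactone enolate is protonated at C11, and the enolate of one acetyl group (C13) attacks the lactone carbonyl C12 in a 6-(enolendo)-exo-trig Claisen condensation whose tetrahedral intermediate (a 2-oxabicyclo[3.2.1]octane) collapses with release of the C9 alkoxide and is driven by formation of the stabilised 1,3-dione enolate; the closest known reaction type is the Michael–Claisen synthesis of cyclohexane-1,3-diones from 1,3-dicarbonyl compounds and α,β-unsaturated esters. C10 should be set by attack anti to the bulky C9 substituent of the γ-substituted butenolide, and C11 by protonation and equilibration of the lactone enolate trans to the new C10 substituent, which gives the all-trans lactone that maps onto the target. C1 is not stereogenic after the Michael step (two identical acetyl groups) and becomes so only in the ring closure. In the chair-like bicyclic transition state the spectator acetyl should take the axial position anti to the C9–O bridge and away from the enolate oxygen (dipole and allylic-strain minimisation with the non-chelating K+/18-crown-6 counter-ion), leaving the methyl group equatorial, which is the target arrangement (C15 cis to C9). The step needs conjugate addition to win over γ-deprotonation of the butenolide, which the soft, weakly basic diketone enolate under catalytic DBU should secure before the strong base is added, and the acetonide keeps O7 and O8 out of the reaction.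

Step 10
Reactants: 13 2-acetyl-2-methylcyclohexane-1,3-dione with free C9–OH
Product: 14 C12 methyl enol ether (3-methoxy-cyclohex-2-enone, C14 carbonyl retained)
Conditions: MeOH, PPTS (cat.), 3 Å molecular sieves, rt
Reagents that add atoms: methanol, CO
Why: Acid-catalysed enol etherification of the cyclic 1,3-dione under thermodynamic control, which should place the methoxy group on C12, the carbonyl remote from the quaternary C1, as is usual for 4,4-disubstituted cyclohexane-1,3-diones; no stereocentre is formed.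

Step 11
Reactants: 15 acrolein
Product: 17 2-bromoacrolein, via 2,3-dibromopropanal 16 (not isolated)
Conditions: Br2, CH2Cl2, −78 °C; then Et3N, −78 °C to 0 °C
Reagents that add atoms: bromine, BrBr
Why: Bromination of the alkene followed by amine-induced dehydrobromination (addition–elimination) gives the α-bromo enal; no stereocentre.

Step 12
Reactants: 14 C12 methyl enol ether; 17 2-bromoacrolein
Product: 18 β-hydroxy ketone (C2 ketone, C4 carbinol as epimer mixture, C5 vinyl bromide)
Conditions: (c-C6H11)2BCl (2.5 equiv), Et3N, Et2O, −78 °C to 0 °C; then 17, −78 °C; MeOH, pH 7 buffer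
Reagents that add atoms: none
Why: Boron-mediated aldol addition in which (c-C6H11)2BCl/Et3N enolises the methyl ketone only towards C3 (C1 is quaternary) and the boron enolate adds 1,2 to the enal; the new C4 carbinol forms as an epimer mixture that is erased in the next step.

Step 13
Reactants: 18 β-hydroxy ketone
Product: 20 (3E)-5-bromo-3,5(16)-dien-2-one 9-acetate, via bis-acetate 19 (not isolated)
Conditions: Ac2O, pyridine, DMAP (cat.), CH2Cl2, rt; then DBU, rt
Reagents that add atoms: acetic anhydride, CC(=O)OC(C)=O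
Why: Acetylation of both hydroxyls followed by DBU-induced E1cB elimination of the β-acetoxy ketone gives the conjugated (3E)-dienone (thermodynamic geometry) and installs the C9 acetate of the target in the same operation.

Step 14
Reactants: 20 (3E)-5-bromo-3,5(16)-dien-2-one 9-acetate
Product: 21 (2R)-dienol
Conditions: (S)-2-methyl-CBS-oxazaborolidine (0.3 equiv), catecholborane, toluene, −78 °C
Reagents that add atoms: none
Why: Corey–Bakshi–Shibata reduction under reagent control: with the quaternary C1 as the large substituent the (S)-oxazaborolidine should give the (2R)-allylic alcohol, while the less electrophilic vinylogous ester carbonyl at C14 is left untouched.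

Step 15
Reactants: 21 (2R)-dienol
Product: 22 2,9-diacetate
Conditions: Ac2O, pyridine, DMAP (cat.), CH2Cl2, 0 °C to rt
Reagents that add atoms: acetic anhydride, CC(=O)OC(C)=O
Why: DMAP-catalysed acetylation of the secondary allylic alcohol; no stereocentre is affected.

Step 16
Reactants: 22 2,9-diacetate
Product: 23 (14S)-allylic alcohol (C12 enol ether retained)
Conditions: NaBH4, CeCl3·7H2O, MeOH/THF, 0 °C; NaHCO3 work-up
Reagents that add atoms: none
Why: Luche 1,2-reduction of the vinylogous ester carbonyl: in the preferred half-chair the C1 carbinol arm and the C10 side chain are trans-diaxial (this avoids the syn-diaxial C15/C20 methyl pair), so hydride should attack C14 antiperiplanar to the axial C1 arm, from the β face, giving the (14S)-alcohol cis to the C2 arm.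

Step 17
Reactants: 23 (14S)-allylic alcohol
Product: 24 14-butyrate
Conditions: butyric anhydride, Et3N, DMAP, CH2Cl2, rt
Reagents that add atoms: butyric anhydride, CCCC(=O)OC(=O)CCC
Why: DMAP-catalysed acylation of the only free hydroxyl under basic, non-ionising conditions that spare the acid-sensitive 3-methoxyallyl system; no stereocentre is affected.

Step 18
Reactants: 24 14-butyrate
Product: 25 C6 aldehyde (C5 vinyl bromide retained)
Conditions: MeI, CaCO3, MeCN/H2O (4:1), 45 °C
Reagents that add atoms: water, O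
Why: S-Methylation of the dithiane and hydrolysis of the sulfonium salt under CaCO3 buffering releases the C6 aldehyde under near-neutral conditions that the enol ether, the esters and the vinyl bromide tolerate, and that should not epimerise C7.

Step 19
Reactants: 25 C6 aldehyde
Product: 26 ten-membered C6 allylic alcohol (C6 epimer mixture)
Conditions: CrCl2 (10 equiv), NiCl2 (cat.), DMSO/THF, rt, high dilution
Reagents that add atoms: none
Why: Intramolecular Nozaki–Hiyama–Kishi reaction: nickel-catalysed formation of the C5 vinylchromium species and its chemoselective addition to the aldehyde closes the ten-membered ring (C5–C6) at high dilution; the C6 carbinol is expected as an epimer mixture that is erased in the next step.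

Step 20
Reactants: 26 ten-membered C6 allylic alcohol
Product: 27 C6 ketone (cross-conjugated with C5=C16 and C3=C4)
Conditions: Dess–Martin periodinane, NaHCO3, CH2Cl2, 0 °C
Reagents that add atoms: none
Why: Dess–Martin oxidation of the allylic alcohol converges both C6 epimers on one enone; no stereocentre is formed.

Step 21
Reactants: 27 C6 ketone
Product: 28 (6R)-allylic alcohol (syn to O7)
Conditions: NaBH4, CeCl3·7H2O, MeOH, −78 °C
Reagents that add atoms: none
Why: Luche 1,2-reduction of the α'-alkoxy enone under non-chelation control (hydride anti to the C7–O bond) should give the (6R)-alcohol, the epimer required for an invertive chlorination.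

Step 22
Reactants: 28 (6R)-allylic alcohol
Product: 29 (6S)-allylic chloride
Conditions: PPh3, hexachloroacetone, CH2Cl2, 0 °C
Reagents that add atoms: hexachloroacetone, ClC(Cl)(Cl)C(=O)C(Cl)(Cl)Cl
Why: Appel-type chlorination in which chloride displaces the oxyphosphonium group by SN2 with inversion and without allylic transposition, which should give the (6S)-chloride of the target.

Step 23
Reactants: 29 (6S)-allylic chloride
Product: 30 7,8,19-triol with the C12 ketone unveiled
Conditions: HF·pyridine, THF, 0 °C to rt; then 1 M HCl (aq), THF, rt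
Reagents that add atoms: water, O
Why: Fluoride cleavage of the silyl ether followed by mild aqueous acid, which hydrolyses the acetonide and C-protonates the enol ether (hydration, as with 3-O-acyl glycals, and not ionisation of the allylic butyrate) to unveil the C12 ketone; the β-butyryloxy ketone, the acetates and the allylic chloride are stable to acid.

Step 24
Reactants: 30 7,8,19-triol
Product: 32 CNP0283653.2 (target), via lactol 31 (not isolated)
Conditions: TEMPO (0.2 equiv), PhI(OAc)2 (2.5 equiv), CH2Cl2, rt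
Reagents that add atoms: none
Why: TEMPO/PhI(OAc)2 oxidation of the primary C19 alcohol to the aldehyde, which the C7 hydroxyl traps as a five-membered lactol that is oxidised on to the γ-lactone (oxidative lactonisation of a 1,4-diol); the tertiary C8 hydroxyl cannot react, C9 is blocked as its acetate, and no stereocentre is changed.

**Compound list**

1 | 1,2:5,6-di-O-isopropylidene-α-D-glucofuranose | CC1(C)OC[C@@H](O1)[C@H]2O[C@@H]3OC(C)(C)O[C@@H]3[C@H]2O | starting material
2 | 1,2:5,6-di-O-isopropylidene-α-D-ribo-hexofuranos-3-ulose | CC1(C)OC[C@@H](O1)[C@H]2O[C@@H]3OC(C)(C)O[C@@H]3C2=O | intermediate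
3 | 3-C-isopropenyl-1,2:5,6-di-O-isopropylidene-α-D-allofuranose | CC1(C)OC[C@@H](O1)[C@H]2O[C@@H]3OC(C)(C)O[C@@H]3[C@@]2(O)C(C)=C | intermediate
4 | 3-C-[(2S)-1-hydroxypropan-2-yl]-1,2:5,6-di-O-isopropylidene-α-D-allofuranose | CC1(C)OC[C@@H](O1)[C@H]2O[C@@H]3OC(C)(C)O[C@@H]3[C@@]2(O)[C@@H](C)CO | intermediate
5 | primary TBDPS ether of 4 | CC1(C)OC[C@@H](O1)[C@H]2O[C@@H]3OC(C)(C)O[C@@H]3[C@@]2(O)[C@@H](C)CO[Si](c4ccccc4)(c4ccccc4)C(C)(C)C | intermediate
6 | C10 aldehyde (1,2-O-isopropylidene pentodialdofuranose) | O=C[C@H]1O[C@@H]2OC(C)(C)O[C@@H]2[C@@]1(O)[C@@H](C)CO[Si](c3ccccc3)(c3ccccc3)C(C)(C)C | intermediate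
7 | ethyl (Z)-2-methyl-enoate on the furanose | CCOC(=O)/C(C)=C\[C@H]1O[C@@H]2OC(C)(C)O[C@@H]2[C@@]1(O)[C@@H](C)CO[Si](c3ccccc3)(c3ccccc3)C(C)(C)C | intermediate
8 | open-chain (Z)-hydroxy ester, C6 dithiane, 7,8,9-triol | CCOC(=O)/C(C)=C\[C@@H](O)[C@](O)([C@@H](C)CO[Si](c1ccccc1)(c1ccccc1)C(C)(C)C)[C@@H](O)C1SCCCS1 | intermediate
9 | α-methylbutenolide 7,8-diol, C6 dithiane | CC1=C[C@@H](OC1=O)[C@](O)([C@@H](C)CO[Si](c2ccccc2)(c2ccccc2)C(C)(C)C)[C@@H](O)C2SCCCS2 | intermediate
10 | butenolide 7,8-O-isopropylidene acetal | CC1=C[C@@H](OC1=O)[C@]2(OC(C)(C)O[C@H]2C3SCCCS3)[C@@H](C)CO[Si](c4ccccc4)(c4ccccc4)C(C)(C)C | intermediate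
11 | 3-methylpentane-2,4-dione | CC(=O)C(C)C(C)=O | starting material
12 | Michael adduct lactone (C1 with methyl and two acetyl groups) | C[C@H]1C(=O)O[C@H]([C@@H]1C(C)(C(C)=O)C(C)=O)[C@]2(OC(C)(C)O[C@H]2C3SCCCS3)[C@@H](C)CO[Si](c4ccccc4)(c4ccccc4)C(C)(C)C | intermediate
13 | 2-acetyl-2-methylcyclohexane-1,3-dione with C9–OH side chain | CC(=O)[C@@]1(C)C(=O)CC(=O)[C@H](C)[C@@H]1[C@@H](O)[C@]2(OC(C)(C)O[C@H]2C3SCCCS3)[C@@H](C)CO[Si](c4ccccc4)(c4ccccc4)C(C)(C)C | intermediate
14 | C12 methyl enol ether | CC(=O)[C@@]1(C)C(=O)C=C(OC)[C@H](C)[C@@H]1[C@@H](O)[C@]2(OC(C)(C)O[C@H]2C3SCCCS3)[C@@H](C)CO[Si](c4ccccc4)(c4ccccc4)C(C)(C)C | intermediate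
15 | acrolein | C=CC=O | starting material
16 | 2,3-dibromopropanal | O=CC(Br)CBr | intermediate
17 | 2-bromoacrolein | C=C(Br)C=O | intermediate
18 | β-hydroxy ketone (C4 epimers) | C=C(Br)C(O)CC(=O)[C@@]1(C)C(=O)C=C(OC)[C@H](C)[C@@H]1[C@@H](O)[C@]2(OC(C)(C)O[C@H]2C3SCCCS3)[C@@H](C)CO[Si](c4ccccc4)(c4ccccc4)C(C)(C)C | intermediate
19 | 4,9-bis-acetate | C=C(Br)C(OC(C)=O)CC(=O)[C@@]1(C)C(=O)C=C(OC)[C@H](C)[C@@H]1[C@@H](OC(C)=O)[C@]2(OC(C)(C)O[C@H]2C3SCCCS3)[C@@H](C)CO[Si](c4ccccc4)(c4ccccc4)C(C)(C)C | intermediate
20 | (3E)-bromodienone 9-acetate | C=C(Br)/C=C/C(=O)[C@@]1(C)C(=O)C=C(OC)[C@H](C)[C@@H]1[C@@H](OC(C)=O)[C@]2(OC(C)(C)O[C@H]2C3SCCCS3)[C@@H](C)CO[Si](c4ccccc4)(c4ccccc4)C(C)(C)C | intermediate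
21 | (2R)-dienol | C=C(Br)/C=C/[C@@H](O)[C@@]1(C)C(=O)C=C(OC)[C@H](C)[C@@H]1[C@@H](OC(C)=O)[C@]2(OC(C)(C)O[C@H]2C3SCCCS3)[C@@H](C)CO[Si](c4ccccc4)(c4ccccc4)C(C)(C)C | intermediate
22 | 2,9-diacetate | C=C(Br)/C=C/[C@@H](OC(C)=O)[C@@]1(C)C(=O)C=C(OC)[C@H](C)[C@@H]1[C@@H](OC(C)=O)[C@]2(OC(C)(C)O[C@H]2C3SCCCS3)[C@@H](C)CO[Si](c4ccccc4)(c4ccccc4)C(C)(C)C | intermediate
23 | (14S)-allylic alcohol | C=C(Br)/C=C/[C@@H](OC(C)=O)[C@@]1(C)[C@@H](O)C=C(OC)[C@H](C)[C@@H]1[C@@H](OC(C)=O)[C@]2(OC(C)(C)O[C@H]2C3SCCCS3)[C@@H](C)CO[Si](c4ccccc4)(c4ccccc4)C(C)(C)C | intermediate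
24 | 14-butyrate | C=C(Br)/C=C/[C@@H](OC(C)=O)[C@@]1(C)[C@@H](OC(=O)CCC)C=C(OC)[C@H](C)[C@@H]1[C@@H](OC(C)=O)[C@]2(OC(C)(C)O[C@H]2C3SCCCS3)[C@@H](C)CO[Si](c4ccccc4)(c4ccccc4)C(C)(C)C | intermediate
25 | C6 aldehyde | C=C(Br)/C=C/[C@@H](OC(C)=O)[C@@]1(C)[C@@H](OC(=O)CCC)C=C(OC)[C@H](C)[C@@H]1[C@@H](OC(C)=O)[C@]2(OC(C)(C)O[C@H]2C=O)[C@@H](C)CO[Si](c3ccccc3)(c3ccccc3)C(C)(C)C | intermediate
26 | ten-membered C6 allylic alcohol (C6 epimers) | C=C1/C=C/[C@@H](OC(C)=O)[C@]2(C)[C@@H]([C@@H](OC(C)=O)[C@]3(OC(C)(C)O[C@H]3C1O)[C@@H](C)CO[Si](c4ccccc4)(c4ccccc4)C(C)(C)C)[C@@H](C)C(OC)=C[C@@H]2OC(=O)CCC | intermediate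
27 | C6 ketone | C=C1/C=C/[C@@H](OC(C)=O)[C@]2(C)[C@@H]([C@@H](OC(C)=O)[C@]3(OC(C)(C)O[C@H]3C1=O)[C@@H](C)CO[Si](c4ccccc4)(c4ccccc4)C(C)(C)C)[C@@H](C)C(OC)=C[C@@H]2OC(=O)CCC | intermediate
28 | (6R)-allylic alcohol | C=C1/C=C/[C@@H](OC(C)=O)[C@]2(C)[C@@H]([C@@H](OC(C)=O)[C@]3(OC(C)(C)O[C@H]3[C@@H]1O)[C@@H](C)CO[Si](c4ccccc4)(c4ccccc4)C(C)(C)C)[C@@H](C)C(OC)=C[C@@H]2OC(=O)CCC | intermediate
29 | (6S)-allylic chloride | C=C1/C=C/[C@@H](OC(C)=O)[C@]2(C)[C@@H]([C@@H](OC(C)=O)[C@]3(OC(C)(C)O[C@H]3[C@H]1Cl)[C@@H](C)CO[Si](c4ccccc4)(c4ccccc4)C(C)(C)C)[C@@H](C)C(OC)=C[C@@H]2OC(=O)CCC | intermediate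
30 | 7,8,19-triol 12-ketone | C=C1/C=C/[C@@H](OC(C)=O)[C@]2(C)[C@@H]([C@@H](OC(C)=O)[C@@](O)([C@@H](O)[C@H]1Cl)[C@@H](C)CO)[C@@H](C)C(=O)C[C@@H]2OC(=O)CCC | intermediate
31 | lactol (C19 hemiacetal with O7) | C=C1/C=C/[C@@H](OC(C)=O)[C@]2(C)[C@@H]([C@@H](OC(C)=O)[C@]3(O)[C@@H](C)C(O)O[C@H]3[C@H]1Cl)[C@@H](C)C(=O)C[C@@H]2OC(=O)CCC | intermediate
32 | CNP0283653.2 | C=C1/C=C/[C@@H](OC(C)=O)[C@]2(C)[C@@H]([C@@H](OC(C)=O)[C@]3(O)[C@@H](C)C(=O)O[C@H]3[C@H]1Cl)[C@@H](C)C(=O)C[C@@H]2OC(=O)CCC | target

**Step count and risks**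

Total step count: 24. Longest linear sequence: 23 steps (steps 1–10 and 12–24, from 1); step 11 is a one-step side branch.

Step 9. What may go wrong: slow conjugate addition to the hindered α-methylbutenolide, with retro-Michael reaction and γ-deprotonation (epimerisation at C9) competing, and incomplete discrimination between the two acetyl groups in the ring closure (C1 epimers). The fallback sets out from 10 and 11 and comes back at 13. Compound 11 is silylated (Me3SiCl, Et3N) to 3-methyl-4-(trimethylsilyloxy)pent-3-en-2-one F1. F1 is added to 10 in a Mukaiyama–Michael reaction catalysed by Me3SiOTf, so the butenolide is activated by a Lewis acid in a non-basic medium; aqueous work-up gives the isolated adduct 12. A separate Dieckmann-type condensation of 12 with LiN(SiMe3)2 at low temperature then gives 13. Because the ring closure is now its own step, the counter-ion (chelating lithium or non-chelating potassium) can be chosen to steer which acetyl group cyclises.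

Step 19. What may go wrong: intermolecular coupling (oligomerisation) and protonolysis of the vinylchromium species outrunning closure of the strained ten-membered ring. The fallback sets out from 25 and comes back at 27, replacing steps 19 and 20. Pinnick oxidation of 25 (NaClO2, NaH2PO4, 2-methyl-2-butene) gives the C6 carboxylic acid F2. 2,2'-Dipyridyl disulfide and PPh3 convert it into the S-(pyridin-2-yl) thioester F3. An intramolecular ketone synthesis between the vinyl bromide and the thioester, mediated by NiBr2(dtbbpy), Cp2ZrCl2 and Zn at high dilution, then forms the C5–C6 bond and gives ketone 27 directly.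

Step 3. What may go wrong: poor facial selectivity in the hydroboration, giving the C17 epimer. The fallback sets out from 2 and comes back at 5. Commercial 2-bromoallyl alcohol is silylated to (2-bromoallyloxy)(tert-butyl)diphenylsilane F4. Bromine–lithium exchange (t-BuLi, −78 °C) and addition to 2 gives 3-C-[3-(TBDPS-oxy)prop-1-en-2-yl]-1,2:5,6-di-O-isopropylidene-α-D-allofuranose F5. Hydroxyl-directed hydrogenation with [Ir(cod)(PCy3)(py)]PF6 and H2 in CH2Cl2 then gives 5. In this sequence the methylene carbon becomes the C18 methyl group instead of C19, so under the same conformational bias it should deliver the C17 configuration opposite to that from hydroboration; the two sequences are stereocomplementary.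

**Further compounds**

F1 | step 9 | 3-methyl-4-(trimethylsilyloxy)pent-3-en-2-one | CC(=O)C(C)=C(C)O[Si](C)(C)C
F2 | step 19 | C6 carboxylic acid from 25 | C=C(Br)/C=C/[C@@H](OC(C)=O)[C@@]1(C)[C@@H](OC(=O)CCC)C=C(OC)[C@H](C)[C@@H]1[C@@H](OC(C)=O)[C@]2(OC(C)(C)O[C@H]2C(=O)O)[C@@H](C)CO[Si](c3ccccc3)(c3ccccc3)C(C)(C)C
F3 | step 19 | S-(pyridin-2-yl) thioester of F2 | C=C(Br)/C=C/[C@@H](OC(C)=O)[C@@]1(C)[C@@H](OC(=O)CCC)C=C(OC)[C@H](C)[C@@H]1[C@@H](OC(C)=O)[C@]2(OC(C)(C)O[C@H]2C(=O)Sc3ccccn3)[C@@H](C)CO[Si](c4ccccc4)(c4ccccc4)C(C)(C)C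
F4 | step 3 | (2-bromoallyloxy)(tert-butyl)diphenylsilane | C=C(Br)CO[Si](c1ccccc1)(c1ccccc1)C(C)(C)C
F5 | step 3 | 3-C-[3-(TBDPS-oxy)prop-1-en-2-yl]-1,2:5,6-di-O-isopropylidene-α-D-allofuranose | CC1(C)OC[C@@H](O1)[C@H]2O[C@@H]3OC(C)(C)O[C@@H]3[C@@]2(O)C(=C)CO[Si](c4ccccc4)(c4ccccc4)C(C)(C)C
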